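**Plan**

1. Retrosynthetic cuts, in order: (a) the two aryl O–benzyl bonds; (b) in one operation the succinate ester bond at C4'–O, the chain bond C1'–C2' and the lactone bond O2–C1; (c) the C3/C1' epoxide back to a chloromethyl lactone; (d) the aryl bond C4a–C4; (e) the aryl bond C8a–C1. Numbering: isochromanone C1(=O), O2, C3, C4, C4a, C5–C8, C8a; side chain C1'–C5' counted from C3, with the ester oxygen on C4'.
2. Enabling feature: O2 sits on C3, next to C1', so O2–C3–C1' is a terminal epoxide retron. The C3 alkoxide released when a carbon nucleophile attacks C1' is held by C4–C4a–C8a at six-ring distance from the ester carbon C1, so it closes the δ-lactone ring (O2, C3, C4, C4a, C8a, C1) by itself. The second oxygen, on C4' (1,5 to C3), cannot lactonise and stays free for succinic anhydride.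
3. Forward order: bromohydroquinone → dibenzyl ether → ortho-lithiation/carboxylation (C8a–C1) → arylmagnesium opening of (S)-epichlorohydrin (C4a–C4, lactone ring closed a first time) → methoxide reopening to the (S)-epoxy ester → one-pot union with the alkoxide-Grignard reagent of (S)-4-chlorobutan-2-ol and succinic anhydride (chain joined, lactone closed for good, succinate installed) → hydrogenolysis.
4. Stereochemistry: C3 (R in the target) comes from (S)-epichlorohydrin and is never a reacting centre; C4' (S) comes from (S)-butane-1,3-diol.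

Key step: step 7

Remark: read from the SMILES, the target is (3R) at the lactone carbon and (S) at the side-chain carbinol carbon; bromohydroquinone, (S)-epichlorohydrin, (S)-butane-1,3-diol and succinic anhydride are taken as commercial.

**Route**

Step 1
Reactants: 1 2-bromobenzene-1,4-diol
Product: 2 1,4-bis(benzyloxy)-2-bromobenzene
Conditions: BnBr (2.3 equiv), K2CO3, DMF, 60 °C, N2
Reagents that add atoms: benzyl bromide, BrCc1ccccc1
Why: Williamson etherification of both phenols gives a protecting group that tolerates amide bases, organomagnesium reagents and methoxide and is removed by hydrogenolysis at the end.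

Step 2
Reactants: 2 1,4-bis(benzyloxy)-2-bromobenzene
Product: 4 methyl 3,6-bis(benzyloxy)-2-bromobenzoate, via aryllithium 3 (not isolated)
Conditions: LDA, THF, −78 °C; then ClCO2Me (excess), −78 °C → rt
Reagents that add atoms: methyl chloroformate, COC(=O)Cl
Why: Directed ortho-lithiation with the non-nucleophilic amide base should remove the only ring hydrogen flanked by Br and OBn, and the ortho-bromoaryllithium is acylated at −78 °C before it can lose LiBr, the hindered ester resisting a second addition.

Step 3
Reactants: 4 methyl 3,6-bis(benzyloxy)-2-bromobenzoate; 5 (S)-epichlorohydrin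
Product: 8 (3S)-5,8-bis(benzyloxy)-3-(chloromethyl)-3,4-dihydro-1H-isochromen-1-one, via arylmagnesium chloride 6 (not isolated), via chlorohydrin alkoxide 7 (not isolated)
Conditions: i-PrMgCl·LiCl, THF, −20 °C; then CuI (10 mol %), 5 (1.5 equiv), −30 °C → rt; aq. NH4Cl
Reagents that add atoms: none
Why: Ester-assisted Br/Mg exchange followed by copper-catalysed SN2 opening of the epoxide at its CH2 carbon forms C4a–C4, and the resulting alkoxide should lactonise onto the ortho ester (6-exo-trig), the stereocentre of 5 never being a reacting centre.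

Step 4
Reactants: 8 (3S)-5,8-bis(benzyloxy)-3-(chloromethyl)-3,4-dihydro-1H-isochromen-1-one
Product: 10 methyl 3,6-bis(benzyloxy)-2-{[(2S)-oxiran-2-yl]methyl}benzoate, via ring-opened chlorohydrin alkoxide 9 (not isolated)
Conditions: NaOMe (1.2 equiv), MeOH–THF, 0 °C → rt
Reagents that add atoms: sodium methoxide, C[O-].[Na+]
Why: Halolactone-to-epoxy-ester conversion: reversible methanolysis of the lactone exposes the C3 alkoxide, which closes irreversibly onto CH2Cl (intramolecular Williamson, 3-exo-tet) with the configuration at C3 untouched, and any uncyclised chlorohydrin ester carried over from step 3 converges on the same product.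

Step 5
Reactants: 11 (S)-butane-1,3-diol
Product: 12 (3S)-3-hydroxybutyl 4-methylbenzenesulfonate
Conditions: TsCl (1.0 equiv), Et3N, CH2Cl2, −20 → 0 °C
Reagents that add atoms: 4-toluenesulfonyl chloride, Cc1ccc(cc1)S(=O)(=O)Cl
Why: Selective sulfonylation of the primary hydroxyl over the hindered secondary one at low temperature, leaving the stereocentre untouched.

Step 6
Reactants: 12 (3S)-3-hydroxybutyl 4-methylbenzenesulfonate
Product: 13 (2S)-4-chlorobutan-2-ol
Conditions: LiCl, DMF, 60 °C; distillation
Reagents that add atoms: lithium chloride, [Li+].[Cl-]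
Why: SN2 displacement of the primary tosylate by chloride (Finkelstein-type) under non-basic conditions, so that neither oxetane formation nor the carbinol stereocentre is at issue.

Step 7
Reactants: 10 methyl 3,6-bis(benzyloxy)-2-{[(2S)-oxiran-2-yl]methyl}benzoate; 13 (2S)-4-chlorobutan-2-ol; 14 succinic anhydride
Product: 18 4-{[(2S)-5-[(3R)-5,8-bis(benzyloxy)-1-oxo-3,4-dihydro-1H-isochromen-3-yl]pentan-2-yl]oxy}-4-oxobutanoic acid, via alkoxide-Grignard reagent 15 (not isolated), via bis-alkoxide 16 (not isolated), via lactone alkoxide 17 (not isolated)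
Conditions: 13 (1.2 equiv), i-PrMgCl, THF, −20 °C, then Mg (BrCH2CH2Br-activated), reflux; CuI (10 mol %), 10, −40 → 0 °C, then rt; 14 (4 equiv), DMAP (cat.), 0 °C → rt; 1 M HCl
Reagents that add atoms: none
Why: Deprotonation of 13 and Mg insertion give the alkoxide-Grignard reagent 15, whose copper-catalysed SN2 attack on the unsubstituted epoxide carbon C1' of 10 forms the C1'–C2' bond and releases the C3 alkoxide (16); the closest known reaction type is the CuI-catalysed opening of terminal epoxides by 3-(chloromagnesiooxy)alkylmagnesium chlorides and by ordinary Grignard reagents in the presence of esters at low temperature. On warming, the C3 alkoxide closes the δ-lactone ring (O2, C3, C4, C4a, C8a, C1) by 6-exo-trig acyl substitution at the ester carbon with loss of methoxide (17), as metal alkoxides do in toluate-anion/aldehyde routes to 8-alkoxy-3,4-dihydroisocoumarins. The surviving C4' alkoxide then opens succinic anhydride (DMAP) to the hemisuccinate, a second equivalent of anhydride scavenging the methoxide. No new stereocentre is formed: C3 is carried over from the epoxide because the nucleophile attacks CH2 and never the stereogenic carbon (S in 10 becomes R in 18 only through the change in CIP priorities), and C4' comes unchanged from 11. The step needs regioselectivity for the terminal epoxide carbon (secured by copper catalysis and sterics), chemoselectivity for the epoxide over the ester carbonyl (secured by the two ortho substituents on the benzoate, the low temperature and the small excess of 15) and site-selective acylation (secured because the C3 oxygen is already locked in the lactone, whereas lactonisation from the C4' oxygen would need a ten-membered ring).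

Step 8
Reactants: 18 4-{[(2S)-5-[(3R)-5,8-bis(benzyloxy)-1-oxo-3,4-dihydro-1H-isochromen-3-yl]pentan-2-yl]oxy}-4-oxobutanoic acid
Product: 19 aspergimarin B, 4-{[(2S)-5-[(3R)-5,8-dihydroxy-1-oxo-3,4-dihydro-1H-isochromen-3-yl]pentan-2-yl]oxy}-4-oxobutanoic acid
Conditions: H2 (1 atm), 10% Pd/C, EtOAc, rt; filtration under argon
Reagents that add atoms: none
Why: Hydrogenolysis of the two aryl benzyl ethers under neutral conditions should leave the lactone, the secondary succinate ester, the free acid and both stereocentres (neither benzylic) untouched.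

**Compound list**

1 | 2-bromobenzene-1,4-diol (bromohydroquinone) | Oc1ccc(O)c(Br)c1 | starting material
2 | 1,4-bis(benzyloxy)-2-bromobenzene | Brc1cc(OCc2ccccc2)ccc1OCc1ccccc1 | intermediate
3 | [3,6-bis(benzyloxy)-2-bromophenyl]lithium | [Li]c1c(Br)c(OCc2ccccc2)ccc1OCc1ccccc1 | intermediate (not isolated)
4 | methyl 3,6-bis(benzyloxy)-2-bromobenzoate | COC(=O)c1c(Br)c(OCc2ccccc2)ccc1OCc1ccccc1 | intermediate
5 | (S)-epichlorohydrin, (2S)-2-(chloromethyl)oxirane | ClC[C@@H]1CO1 | starting material
6 | [3,6-bis(benzyloxy)-2-(methoxycarbonyl)phenyl]magnesium chloride (LiCl complex) | COC(=O)c1c([Mg]Cl)c(OCc2ccccc2)ccc1OCc1ccccc1 | intermediate (not isolated)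
7 | chloromagnesium (2S)-1-[3,6-bis(benzyloxy)-2-(methoxycarbonyl)phenyl]-3-chloropropan-2-olate | COC(=O)c1c(C[C@@H](CCl)O[Mg]Cl)c(OCc2ccccc2)ccc1OCc1ccccc1 | intermediate (not isolated)
8 | (3S)-5,8-bis(benzyloxy)-3-(chloromethyl)-3,4-dihydro-1H-isochromen-1-one | ClC[C@@H]1Cc2c(OCc3ccccc3)ccc(OCc3ccccc3)c2C(=O)O1 | intermediate
9 | sodium (2S)-1-[3,6-bis(benzyloxy)-2-(methoxycarbonyl)phenyl]-3-chloropropan-2-olate | COC(=O)c1c(C[C@@H](CCl)[O-])c(OCc2ccccc2)ccc1OCc1ccccc1.[Na+] | intermediate (not isolated)
10 | methyl 3,6-bis(benzyloxy)-2-{[(2S)-oxiran-2-yl]methyl}benzoate | COC(=O)c1c(C[C@H]2CO2)c(OCc2ccccc2)ccc1OCc1ccccc1 | intermediate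
11 | (S)-butane-1,3-diol | C[C@H](O)CCO | starting material
12 | (3S)-3-hydroxybutyl 4-methylbenzenesulfonate | C[C@H](O)CCOS(=O)(=O)c1ccc(C)cc1 | intermediate
13 | (2S)-4-chlorobutan-2-ol | C[C@H](O)CCCl | intermediate
14 | succinic anhydride | O=C1CCC(=O)O1 | starting material
15 | chloromagnesium (2S)-4-(chloromagnesio)butan-2-olate | C[C@H](O[Mg]Cl)CC[Mg]Cl | intermediate (not isolated)
16 | methyl 3,6-bis(benzyloxy)-2-[(2R,6S)-2,6-bis(chloromagnesiooxy)heptyl]benzoate | COC(=O)c1c(C[C@@H](CCC[C@H](C)O[Mg]Cl)O[Mg]Cl)c(OCc2ccccc2)ccc1OCc1ccccc1 | intermediate (not isolated)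
17 | chloromagnesium (2S)-5-[(3R)-5,8-bis(benzyloxy)-1-oxo-3,4-dihydro-1H-isochromen-3-yl]pentan-2-olate | C[C@@H](CCC[C@@H]1Cc2c(OCc3ccccc3)ccc(OCc3ccccc3)c2C(=O)O1)O[Mg]Cl | intermediate (not isolated)
18 | 4-{[(2S)-5-[(3R)-5,8-bis(benzyloxy)-1-oxo-3,4-dihydro-1H-isochromen-3-yl]pentan-2-yl]oxy}-4-oxobutanoic acid | C[C@@H](CCC[C@@H]1Cc2c(OCc3ccccc3)ccc(OCc3ccccc3)c2C(=O)O1)OC(=O)CCC(=O)O | intermediate
19 | aspergimarin B | C[C@@H](CCC[C@@H]1Cc2c(O)ccc(O)c2C(=O)O1)OC(=O)CCC(=O)O | target

**Summary**

Total step count: 8. Longest linear sequence: 6 steps (steps 1, 2, 3, 4, 7, 8); steps 5 and 6 make the side-chain fragment.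

Steps most likely to fail:

Step 7. Magnesium insertion into the chloro-alkoxide may be sluggish or incomplete. Residual C–Mg may add to the ester or lactone carbonyl on warming. Acylation may also occur at the C3 oxygen if lactonisation lags behind. The fallback is a protected, stepwise union that sets out from 13 and comes back at 18. Silylation of 13 (TBSCl, imidazole, DMF) would give (S)-tert-butyl[(4-chlorobutan-2-yl)oxy]dimethylsilane F1. Magnesium insertion (Mg, THF, reflux) would give {(3S)-3-[(tert-butyldimethylsilyl)oxy]butyl}magnesium chloride F2. F2 is added to 10 with CuI (10 mol %) at −40 °C and quenched cold, which should give the hydroxy ester methyl 3,6-bis(benzyloxy)-2-[(2R,6S)-6-[(tert-butyldimethylsilyl)oxy]-2-hydroxyheptyl]benzoate F3. Aqueous HCl in THF, followed by catalytic TsOH in toluene, removes the silyl group and closes the lactone to (3R)-5,8-bis(benzyloxy)-3-[(4S)-4-hydroxypentyl]-3,4-dihydro-1H-isochromen-1-one F4. Acylation of F4 with 14 (DMAP, Et3N, CH2Cl2) then gives 18.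

Step 3. Br/Mg exchange on the electron-rich, doubly ortho-substituted bromide may be slow. The ester-bearing arylmagnesium may condense with itself. Direct displacement of chloride may compete with epoxide opening, which would erode the enantiomeric purity. The fallback sets out from 4 and comes back at 10, with no organomagnesium and no epichlorohydrin. Stille allylation (allyltributylstannane, Pd(PPh3)4, toluene, 110 °C) would give methyl 2-allyl-3,6-bis(benzyloxy)benzoate F5. Epoxidation (mCPBA, NaHCO3, CH2Cl2) would give racemic methyl 3,6-bis(benzyloxy)-2-(oxiran-2-ylmethyl)benzoate F6. Hydrolytic kinetic resolution with the (salen)Co(III)OAc antipode that hydrolyses the (R)-epoxide (expected to be the (S,S)-complex; 0.55 equiv H2O, THF, rt) should leave the (S)-epoxide 10.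

Step 2. The ortho-bromoaryllithium may lose LiBr (aryne formation) before it is acylated, or metalation may compete at a benzylic OCH2 group. The fallback sets out from 2 and comes back at 6. Br/Li exchange (n-BuLi, THF, −78 °C) would give [2,5-bis(benzyloxy)phenyl]lithium F7, which is added to excess ClCO2Me to give methyl 2,5-bis(benzyloxy)benzoate F8. Ester-directed magnesiation with TMPMgCl·LiCl (THF, 0 °C) at the ring C–H flanked by CO2Me and OBn should give the arylmagnesium 6, which is carried directly into the epichlorohydrin opening of step 3.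

**Further compounds**

F1 | step 7 | (S)-tert-butyl[(4-chlorobutan-2-yl)oxy]dimethylsilane | C[C@@H](CCCl)O[Si](C)(C)C(C)(C)C
F2 | step 7 | {(3S)-3-[(tert-butyldimethylsilyl)oxy]butyl}magnesium chloride | C[C@@H](CC[Mg]Cl)O[Si](C)(C)C(C)(C)C
F3 | step 7 | methyl 3,6-bis(benzyloxy)-2-[(2R,6S)-6-[(tert-butyldimethylsilyl)oxy]-2-hydroxyheptyl]benzoate | COC(=O)c1c(C[C@H](O)CCC[C@H](C)O[Si](C)(C)C(C)(C)C)c(OCc2ccccc2)ccc1OCc1ccccc1
F4 | step 7 | (3R)-5,8-bis(benzyloxy)-3-[(4S)-4-hydroxypentyl]-3,4-dihydro-1H-isochromen-1-one | C[C@@H](CCC[C@@H]1Cc2c(OCc3ccccc3)ccc(OCc3ccccc3)c2C(=O)O1)O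
F5 | step 3 | methyl 2-allyl-3,6-bis(benzyloxy)benzoate | COC(=O)c1c(CC=C)c(OCc2ccccc2)ccc1OCc1ccccc1
F6 | step 3 | racemic methyl 3,6-bis(benzyloxy)-2-(oxiran-2-ylmethyl)benzoate | COC(=O)c1c(CC2CO2)c(OCc2ccccc2)ccc1OCc1ccccc1
F7 | step 2 | [2,5-bis(benzyloxy)phenyl]lithium | [Li]c1cc(OCc2ccccc2)ccc1OCc1ccccc1
F8 | step 2 | methyl 2,5-bis(benzyloxy)benzoate | COC(=O)c1cc(OCc2ccccc2)ccc1OCc1ccccc1
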